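Ring A (C9–C14) is a cyclohex-3-ene with C8 on C9 and its alkene at C11=C12; C8, C9, C14, C13, C12 and one oxygen therefore make a δ-lactone that is one bond, C9–C10, short of the carbocycle. The route rests on forging that bond by Ireland–Claisen rearrangement of the lactone silyl ketene acetal: a single operation builds ring A, places the alkene, frees C8 as a carboxyl group and sets C9 and C10 against C13. The precursor is the cis-4,4,5-trimethyl δ-lactone carrying a (Z)-but-2-en-2-yl group on its carbinol carbon C12. C3 is set last by copper-catalysed SN2′ alkenylation of an allylic phosphate.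

Key step: step 8

Numbering used throughout (target atoms): C1=C2 is the vinyl group on quaternary C3; C4=C5 is the (E)-alkene; C6–C8 link it to ring A (C9–C14, gem-dimethyl on C14); C15–C22 is the second arm with methylidene groups on C18 and C22.

Assumption: the carbene L1 = (4R,5R)-1-(2,6-diisopropylphenyl)-4,5-diphenyl-3-(2-sulfonatophenyl)imidazolidin-2-ylidene, used as its disilver complex Ag2(L1)2 (made beforehand from the imidazolinium sulfonate and Ag2O), is taken to deliver the alkenyl group to the face of the (E)-phosphate that gives 3S; if the sense proves opposite, the mirror-image ligand is used.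

Remark: the lithium reagent made from (2Z)-2-bromobut-2-ene keeps the geometry of the bromide but is named (2E) by the sequence rule.

**Part 1 – lactone, ring A and the C8 aldehyde**

Step 1
Reactants: 1 3,3-dimethylpent-4-enoic acid; 2 (4S)-4-benzyl-1,3-oxazolidin-2-one
Product: 4 (4S)-4-benzyl-3-(3,3-dimethylpent-4-enoyl)-1,3-oxazolidin-2-one, via mixed pivalic anhydride 3 (not isolated)
Conditions: t-BuCOCl, Et3N, THF, −20 °C; then 2, LiCl, −20 °C → rt
Reagents that add atoms: none
Why: N-acylation of the oxazolidinone through the mixed anhydride (acyl transfer) should occur at the less hindered carbonyl of 3 and installs the chiral auxiliary without touching the vinyl group.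

Step 2
Reactants: 4 (4S)-4-benzyl-3-(3,3-dimethylpent-4-enoyl)-1,3-oxazolidin-2-one
Product: 6 (4S)-4-benzyl-3-[(2S)-2,3,3-trimethylpent-4-enoyl]-1,3-oxazolidin-2-one, via sodium enolate 5 (not isolated)
Conditions: NaN(SiMe3)2, THF, −78 °C; MeI, −78 → −40 °C
Reagents that add atoms: iodomethane, CI
Why: In this Evans asymmetric alkylation the chelated (Z)-enolate 5 should be methylated on the face away from the benzyl group, which sets C13 as (S) next to the quaternary C14.

Step 3
Reactants: 6 (4S)-4-benzyl-3-[(2S)-2,3,3-trimethylpent-4-enoyl]-1,3-oxazolidin-2-one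
Product: 7 (2S)-2,3,3-trimethylpent-4-en-1-ol
Conditions: LiBH4, MeOH (1 equiv), Et2O, 0 °C
Reagents that add atoms: none
Why: Reductive cleavage of the N-acyl oxazolidinone by borohydride attacks the exocyclic carbonyl, so the primary alcohol should be released with C13 untouched and the auxiliary recovered.

Step 4
Reactants: 7 (2S)-2,3,3-trimethylpent-4-en-1-ol
Product: 8 (2S)-2,3,3-trimethylpent-4-enal
Conditions: Dess–Martin periodinane, CH2Cl2, 0 °C → rt
Reagents that add atoms: none
Why: Dess–Martin oxidation under non-basic conditions should give the α-branched aldehyde without epimerising C13, whose hydrogen is shielded by the adjacent quaternary carbon.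

Step 5
Reactants: 8 (2S)-2,3,3-trimethylpent-4-enal; 9 (2Z)-2-bromobut-2-ene
Product: 11 (2Z,4R,5S)-3,5,6,6-tetramethylocta-2,7-dien-4-ol, via alkenyllithium 10 (not isolated)
Conditions: 9, t-BuLi (2 equiv), Et2O, −78 °C; then 8, −78 °C; H2O
Reagents that add atoms: none
Why: Bromine–lithium exchange keeps the alkene geometry, and Felkin–Anh 1,2-addition of 10 anti to the bulky 2-methylbut-3-en-2-yl group of 8 should set C12 syn to the C13 methyl.

Step 6
Reactants: 11 (2Z,4R,5S)-3,5,6,6-tetramethylocta-2,7-dien-4-ol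
Product: 13 (4S,5R,6Z)-3,3,4,6-tetramethyloct-6-ene-1,5-diol, via bis-borane adduct 12 (not isolated)
Conditions: 9-BBN (2.5 equiv), THF, 0 °C → rt; then NaOH, H2O2, 0 °C → rt
Reagents that add atoms: hydrogen peroxide, OO
Why: Hydroboration–oxidation with the bulky 9-BBN should select the monosubstituted vinyl group over the trisubstituted alkene and place the hydroxyl on terminal C8.

Step 7
Reactants: 13 (4S,5R,6Z)-3,3,4,6-tetramethyloct-6-ene-1,5-diol
Product: 15 (5S,6R)-6-[(2Z)-but-2-en-2-yl]-4,4,5-trimethyloxan-2-one, via lactol 14 (not isolated)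
Conditions: TEMPO (cat.), PhI(OAc)2, CH2Cl2, rt
Reagents that add atoms: none
Why: In this TEMPO-catalysed oxidative lactonisation the unhindered primary alcohol should be oxidised first, the hydroxy aldehyde closes to lactol 14 (helped by the gem-dimethyl group) and 14 is oxidised on to the δ-lactone with C12 and C13 unchanged.

Step 8
Reactants: 15 (5S,6R)-6-[(2Z)-but-2-en-2-yl]-4,4,5-trimethyloxan-2-one
Product: 19 (1R,2R,5R)-2,3,5,6,6-pentamethylcyclohex-3-ene-1-carboxylic acid, via lithium enolate 16 (not isolated), via silyl ketene acetal 17 (not isolated), via silyl ester 18 (not isolated)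
Conditions: LiN(i-Pr)2, THF, −78 °C; t-BuMe2SiCl, DMPU, −78 °C → rt; PhMe, 110 °C; then 1 M HCl, THF
Reagents that add atoms: none
Why: Deprotonation at C9, the only enolisable position, and O-silylation give the ring-locked silyl ketene acetal 17, whose C9=C8–O–C12–C11=C10 array undergoes a concerted suprafacial [3,3] sigmatropic shift that forms C9–C10, breaks C12–O and leaves the alkene at C11=C12 and C8 as a silyl carboxylate. The closest known reaction is the Ireland–Claisen rearrangement of 6-alkenyl δ-lactone silyl ketene acetals to cyclohex-3-enecarboxylic acids; the tert-butyldimethylsilyl acetal is chosen over the trimethylsilyl one because this substrate is more crowded than usual and must survive prolonged heating. Ring A is closed by the sigmatropic C9–C10 bond formation itself, which the two-carbon C14–C13 tether between C9 and C12 forces through a boat-like, bicyclo[2.2.2]octane-shaped transition state. C9 is controlled by the cis lactone, because C10 is delivered to the face of C9 on which the butenyl group and the C13 methyl sit, so C8 ends up trans to that methyl; C10 is controlled by the Z alkene geometry, which turns its methyl toward the C14–C13 bridge and therefore trans to C8 and cis to the C13 methyl. The selectivity needed is rearrangement ahead of C-silylation, self-condensation or loss of the acetal, and it is secured by fast silylation at −78 °C, the aprotic hot step and the absence of any chair or open-chain pathway in the tethered system.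

Step 9
Reactants: 19 (1R,2R,5R)-2,3,5,6,6-pentamethylcyclohex-3-ene-1-carboxylic acid
Product: 20 [(1R,2R,5R)-2,3,5,6,6-pentamethylcyclohex-3-en-1-yl]methanol
Conditions: LiAlH4, THF, 0 °C → reflux
Reagents that add atoms: none
Why: Hydride reduction of the carboxylic acid should give the hindered primary alcohol and cannot disturb the three ring stereocentres.

Step 10
Reactants: 20 [(1R,2R,5R)-2,3,5,6,6-pentamethylcyclohex-3-en-1-yl]methanol
Product: 21 (1R,2R,5R)-2,3,5,6,6-pentamethylcyclohex-3-ene-1-carbaldehyde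
Conditions: Dess–Martin periodinane, CH2Cl2, 0 °C → rt
Reagents that add atoms: none
Why: Dess–Martin oxidation stops at the aldehyde under non-basic conditions, so C9 next to the new carbonyl should keep its configuration, which is also the more stable one.

**Part 2 – C5–C7 unit, chain extension and alkyne**

Step 11
Reactants: 22 (2R)-3-bromo-2-methylpropan-1-ol
Product: 23 [(2R)-3-bromo-2-methylpropoxy](tert-butyl)dimethylsilane
Conditions: t-BuMe2SiCl, imidazole, CH2Cl2, rt
Reagents that add atoms: tert-butyl(chloro)dimethylsilane, CC(C)(C)[Si](C)(C)Cl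
Why: Silyl ether formation protects the primary alcohol (the future C5) and leaves the bromide free for phosphonium salt formation.

Step 12
Reactants: 23 [(2R)-3-bromo-2-methylpropoxy](tert-butyl)dimethylsilane
Product: 24 {(2R)-3-[(tert-butyldimethylsilyl)oxy]-2-methylpropyl}triphenylphosphonium bromide
Conditions: PPh3, PhMe, 110 °C
Reagents that add atoms: triphenylphosphine, c1ccc(cc1)P(c1ccccc1)c1ccccc1
Why: SN2 quaternisation of triphenylphosphine by the primary bromide should give the Wittig salt, and the methyl-bearing centre that becomes C6 is not involved.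

Step 13
Reactants: 24 {(2R)-3-[(tert-butyldimethylsilyl)oxy]-2-methylpropyl}triphenylphosphonium bromide; 21 (1R,2R,5R)-2,3,5,6,6-pentamethylcyclohex-3-ene-1-carbaldehyde
Product: 26 tert-butyldimethyl{[(2S,3Z)-2-methyl-4-[(1R,2R,5R)-2,3,5,6,6-pentamethylcyclohex-3-en-1-yl]but-3-en-1-yl]oxy}silane, via ylide 25 (not isolated)
Conditions: NaN(SiMe3)2, THF, 0 °C; then 21, −78 °C → rt
Reagents that add atoms: none
Why: Wittig olefination with the reactive non-stabilised ylide 25 should join C7 to the hindered aldehyde carbon C8 as the (Z)-alkene, whose geometry is irrelevant because it is reduced next.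

Step 14
Reactants: 26 tert-butyldimethyl{[(2S,3Z)-2-methyl-4-[(1R,2R,5R)-2,3,5,6,6-pentamethylcyclohex-3-en-1-yl]but-3-en-1-yl]oxy}silane
Product: 27 tert-butyldimethyl{[(2S)-2-methyl-4-[(1R,2R,5R)-2,3,5,6,6-pentamethylcyclohex-3-en-1-yl]butyl]oxy}silane
Conditions: TsNHNH2, NaOAc, DME–H2O, 85 °C
Reagents that add atoms: none
Why: Diimide reduction (concerted syn transfer of hydrogen) should saturate the 1,2-disubstituted C7=C8 alkene much faster than the hindered trisubstituted ring alkene and tolerates the silyl ether.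

Step 15
Reactants: 27 tert-butyldimethyl{[(2S)-2-methyl-4-[(1R,2R,5R)-2,3,5,6,6-pentamethylcyclohex-3-en-1-yl]butyl]oxy}silane
Product: 28 (2S)-2-methyl-4-[(1R,2R,5R)-2,3,5,6,6-pentamethylcyclohex-3-en-1-yl]butan-1-ol
Conditions: Bu4NF, THF, rt
Reagents that add atoms: none
Why: Fluoride-mediated desilylation should free the primary alcohol at C5.

Step 16
Reactants: 28 (2S)-2-methyl-4-[(1R,2R,5R)-2,3,5,6,6-pentamethylcyclohex-3-en-1-yl]butan-1-ol
Product: 29 (2S)-2-methyl-4-[(1R,2R,5R)-2,3,5,6,6-pentamethylcyclohex-3-en-1-yl]butanal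
Conditions: Dess–Martin periodinane, CH2Cl2, 0 °C → rt
Reagents that add atoms: none
Why: Dess–Martin oxidation should give the α-methyl aldehyde under conditions that do not epimerise C6.

Step 17
Reactants: 29 (2S)-2-methyl-4-[(1R,2R,5R)-2,3,5,6,6-pentamethylcyclohex-3-en-1-yl]butanal
Product: 30 (3S)-3-methyl-5-[(1R,2R,5R)-2,3,5,6,6-pentamethylcyclohex-3-en-1-yl]pent-1-yne
Conditions: dimethyl (1-diazo-2-oxopropyl)phosphonate, K2CO3, MeOH, 0 °C → rt
Reagents that add atoms: dimethyl (1-diazo-2-oxopropyl)phosphonate, COP(=O)(OC)C(=[N+]=[N-])C(C)=O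
Why: Seyferth–Gilbert homologation in the Ohira–Bestmann variant should convert the aldehyde into the terminal alkyne C5≡C4 under mild carbonate conditions that preserve α-methyl stereocentres.

**Part 3 – C1–C3/C15–C22 allylic phosphate (both methyl-branched centres from one building block, 36)**

Step 18
Reactants: 2 (4S)-4-benzyl-1,3-oxazolidin-2-one; 31 3-methylbut-2-enoyl chloride
Product: 33 (4S)-4-benzyl-3-(3-methylbut-2-enoyl)-1,3-oxazolidin-2-one, via lithium salt 32 (not isolated)
Conditions: n-BuLi, THF, −78 °C; then 31, −78 → 0 °C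
Reagents that add atoms: none
Why: N-acylation of the lithiated oxazolidinone 32 with the acid chloride (acyl substitution) should give the unsaturated imide cleanly.

Step 19
Reactants: 33 (4S)-4-benzyl-3-(3-methylbut-2-enoyl)-1,3-oxazolidin-2-one
Product: 35 (4S)-4-benzyl-3-[(2S)-2,3-dimethylbut-3-enoyl]-1,3-oxazolidin-2-one, via sodium dienolate 34 (not isolated)
Conditions: NaN(SiMe3)2, THF, −78 °C; MeI, −78 °C
Reagents that add atoms: iodomethane, CI
Why: In this deconjugative Evans alkylation γ-deprotonation gives the chelated dienolate 34, which should be methylated at the α-carbon on the face away from the benzyl group to set the (S) centre and reveal the isopropenyl group.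

Step 20
Reactants: 35 (4S)-4-benzyl-3-[(2S)-2,3-dimethylbut-3-enoyl]-1,3-oxazolidin-2-one
Product: 36 (2S)-2,3-dimethylbut-3-en-1-ol
Conditions: LiBH4, MeOH (1 equiv), Et2O, 0 °C
Reagents that add atoms: none
Why: Borohydride cleavage of the imide (reductive removal of the auxiliary) should give the homoallylic alcohol with the α-stereocentre intact.

Step 21
Reactants: 36 (2S)-2,3-dimethylbut-3-en-1-ol
Product: 37 (3S)-4-bromo-2,3-dimethylbut-1-ene
Conditions: CBr4, PPh3, CH2Cl2, 0 °C
Reagents that add atoms: tetrabromomethane, BrC(Br)(Br)Br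
Why: Appel bromination replaces the primary hydroxyl by SN2 at the CH2 carbon and so should not touch the adjacent stereocentre.

Step 22
Reactants: 37 (3S)-4-bromo-2,3-dimethylbut-1-ene
Product: 38 (3S)-4-bromo-2-(chloromethyl)-3-methylbut-1-ene
Conditions: NaOCl (aq.), CeCl3·7H2O, CH2Cl2–H2O, 0 °C
Reagents that add atoms: sodium hypochlorite, [Na+].[O-]Cl
Why: Ene-type allylic chlorination of the isopropenyl group should deliver chlorine to the terminal carbon and take the proton from the methyl group, so the alkene re-forms as a methylidene and the neighbouring stereocentre is kept.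

Step 23
Reactants: 37 (3S)-4-bromo-2,3-dimethylbut-1-ene; 38 (3S)-4-bromo-2-(chloromethyl)-3-methylbut-1-ene
Product: 40 (3R,7S)-8-bromo-2,3,7-trimethyl-6-methylideneoct-1-ene, via Grignard reagent 39 (not isolated)
Conditions: 37, Mg, THF, rt; then 38, Li2CuCl4 (cat.), THF, −78 → 0 °C
Reagents that add atoms: none
Why: Copper-catalysed cross-coupling of the alkyl Grignard reagent with the allylic chloride should form C19–C20, since the 2-substituted allyl unit gives the same product by direct or allylic attack and the primary bromide of 38 is far less reactive.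

Step 24
Reactants: 41 2-[(tert-butyldimethylsilyl)oxy]acetaldehyde; 42 ethyl 2-(triphenyl-λ5-phosphanylidene)propanoate
Product: 43 ethyl (2E)-4-[(tert-butyldimethylsilyl)oxy]-2-methylbut-2-enoate
Conditions: CH2Cl2, rt
Reagents that add atoms: none
Why: Wittig olefination with the stabilised α-methyl ylide should give the (E)-trisubstituted enoate that fixes the C2=C3 geometry.

Step 25
Reactants: 43 ethyl (2E)-4-[(tert-butyldimethylsilyl)oxy]-2-methylbut-2-enoate
Product: 44 (2E)-4-[(tert-butyldimethylsilyl)oxy]-2-methylbut-2-en-1-ol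
Conditions: i-Bu2AlH, CH2Cl2, −78 °C
Reagents that add atoms: none
Why: 1,2-Hydride reduction of the conjugated ester should give the allylic alcohol with the (E) geometry unchanged.

Step 26
Reactants: 44 (2E)-4-[(tert-butyldimethylsilyl)oxy]-2-methylbut-2-en-1-ol
Product: 46 tert-butyl{[(2E)-4-chloro-3-methylbut-2-en-1-yl]oxy}dimethylsilane, via mesylate 45 (not isolated)
Conditions: MsCl, 2,4,6-collidine, LiCl, DMF, 0 °C
Reagents that add atoms: lithium chloride, [Li+].[Cl-]
Why: Chloride displacement of the allylic mesylate formed in the flask (SN2) should give the primary allylic chloride without allylic transposition.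

Step 27
Reactants: 40 (3R,7S)-8-bromo-2,3,7-trimethyl-6-methylideneoct-1-ene; 46 tert-butyl{[(2E)-4-chloro-3-methylbut-2-en-1-yl]oxy}dimethylsilane
Product: 48 tert-butyldimethyl{[(2E,6R,10R)-3,6,10,11-tetramethyl-7-methylidenedodeca-2,11-dien-1-yl]oxy}silane, via Grignard reagent 47 (not isolated)
Conditions: 40, Mg, THF, rt; then 46, Li2CuCl4 (cat.), THF, −78 → 0 °C
Reagents that add atoms: none
Why: Copper-catalysed Grignard–allylic chloride coupling in THF at low temperature, conditions that favour direct substitution at the CH2Cl carbon, should join C16 to C15 and keep the (E) geometry of the trisubstituted alkene.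

Step 28
Reactants: 48 tert-butyldimethyl{[(2E,6R,10R)-3,6,10,11-tetramethyl-7-methylidenedodeca-2,11-dien-1-yl]oxy}silane
Product: 49 (2E,6R,10R)-3,6,10,11-tetramethyl-7-methylidenedodeca-2,11-dien-1-ol
Conditions: Bu4NF, THF, 0 °C
Reagents that add atoms: none
Why: Fluoride-mediated desilylation should free the allylic alcohol without affecting the three alkenes.

Step 29
Reactants: 49 (2E,6R,10R)-3,6,10,11-tetramethyl-7-methylidenedodeca-2,11-dien-1-ol
Product: 50 diethyl (2E,6R,10R)-3,6,10,11-tetramethyl-7-methylidenedodeca-2,11-dien-1-yl phosphate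
Conditions: ClP(O)(OEt)2, pyridine, DMAP (cat.), CH2Cl2, 0 °C
Reagents that add atoms: diethyl chlorophosphate, CCOP(=O)(Cl)OCC
Why: O-Phosphorylation of the allylic alcohol should give the leaving group required for copper-catalysed allylic substitution.

**Part 4 – union of the fragments**

Step 30
Reactants: 30 (3S)-3-methyl-5-[(1R,2R,5R)-2,3,5,6,6-pentamethylcyclohex-3-en-1-yl]pent-1-yne; 50 diethyl (2E,6R,10R)-3,6,10,11-tetramethyl-7-methylidenedodeca-2,11-dien-1-yl phosphate
Product: 52 (3R,5R,6R)-5-[(3S,4E,6S,9R,13R)-6-ethenyl-3,6,9,13,14-pentamethyl-10-methylidenepentadeca-4,14-dien-1-yl]-1,3,4,4,6-pentamethylcyclohex-1-ene, via alkenylalane 51 (not isolated)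
Conditions: 30, i-Bu2AlH, hexanes, 55 °C; then 50, CuCl2·2H2O (cat.), Ag2(L1)2 (cat.), THF, −15 °C
Reagents that add atoms: none
Why: syn-Hydroalumination of the terminal alkyne gives the (E)-alkenylalane 51, and carbene–copper-catalysed enantioselective SN2′ allylic substitution of the (E)-phosphate should transfer the alkenyl group to C3 with catalyst control of the quaternary centre (3S) and leave C1=C2 as the vinyl group.

**Compound list**

1 | 3,3-dimethylpent-4-enoic acid | C=CC(C)(C)CC(=O)O | starting material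
2 | (4S)-4-benzyl-1,3-oxazolidin-2-one | O=C1N[C@@H](Cc2ccccc2)CO1 | starting material
3 | 3,3-dimethylpent-4-enoic pivalic anhydride (not isolated) | C=CC(C)(C)CC(=O)OC(=O)C(C)(C)C | intermediate
4 | (4S)-4-benzyl-3-(3,3-dimethylpent-4-enoyl)-1,3-oxazolidin-2-one | C=CC(C)(C)CC(=O)N1[C@@H](Cc2ccccc2)COC1=O | intermediate
5 | sodium (1Z)-1-[(4S)-4-benzyl-2-oxo-1,3-oxazolidin-3-yl]-3,3-dimethylpenta-1,4-dien-1-olate (not isolated) | [Na+].C=CC(C)(C)/C=C(\[O-])N1[C@@H](Cc2ccccc2)COC1=O | intermediate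
6 | (4S)-4-benzyl-3-[(2S)-2,3,3-trimethylpent-4-enoyl]-1,3-oxazolidin-2-one | C=CC(C)(C)[C@H](C)C(=O)N1[C@@H](Cc2ccccc2)COC1=O | intermediate
7 | (2S)-2,3,3-trimethylpent-4-en-1-ol | C=CC(C)(C)[C@H](C)CO | intermediate
8 | (2S)-2,3,3-trimethylpent-4-enal | C=CC(C)(C)[C@H](C)C=O | intermediate
9 | (2Z)-2-bromobut-2-ene | C/C=C(C)\Br | starting material
10 | (2E)-but-2-en-2-yllithium, lithium cis to the C3 methyl as in 9 (not isolated) | C/C=C(C)\[Li] | intermediate
11 | (2Z,4R,5S)-3,5,6,6-tetramethylocta-2,7-dien-4-ol | C/C=C(C)\[C@H](O)[C@@H](C)C(C)(C)C=C | intermediate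
12 | 9-[(4S,5R,6Z)-5-[(9-borabicyclo[3.3.1]nonan-9-yl)oxy]-3,3,4,6-tetramethyloct-6-en-1-yl]-9-borabicyclo[3.3.1]nonane (not isolated) | C/C=C(C)\[C@H](OB1C2CCCC1CCC2)[C@@H](C)C(C)(C)CCB1C2CCCC1CCC2 | intermediate
13 | (4S,5R,6Z)-3,3,4,6-tetramethyloct-6-ene-1,5-diol | C/C=C(C)\[C@H](O)[C@@H](C)C(C)(C)CCO | intermediate
14 | (5S,6R)-6-[(2Z)-but-2-en-2-yl]-4,4,5-trimethyloxan-2-ol, lactol as both anomers (not isolated) | C/C=C(C)\[C@@H]1OC(O)CC(C)(C)[C@@H]1C | intermediate
15 | (5S,6R)-6-[(2Z)-but-2-en-2-yl]-4,4,5-trimethyloxan-2-one (cis lactone) | C/C=C(C)\[C@@H]1OC(=O)CC(C)(C)[C@@H]1C | intermediate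
16 | lithium (2R,3S)-2-[(2Z)-but-2-en-2-yl]-3,4,4-trimethyl-3,4-dihydro-2H-pyran-6-olate (not isolated) | [Li+].C/C=C(C)\[C@@H]1OC([O-])=CC(C)(C)[C@@H]1C | intermediate
17 | tert-butyl({(2R,3S)-2-[(2Z)-but-2-en-2-yl]-3,4,4-trimethyl-3,4-dihydro-2H-pyran-6-yl}oxy)dimethylsilane (not isolated) | C/C=C(C)\[C@@H]1OC(O[Si](C)(C)C(C)(C)C)=CC(C)(C)[C@@H]1C | intermediate
18 | tert-butyldimethylsilyl (1R,2R,5R)-2,3,5,6,6-pentamethylcyclohex-3-ene-1-carboxylate (not isolated) | CC(C)(C)[Si](C)(C)OC(=O)[C@@H]1[C@@H](C)C(C)=C[C@@H](C)C1(C)C | intermediate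
19 | (1R,2R,5R)-2,3,5,6,6-pentamethylcyclohex-3-ene-1-carboxylic acid | OC(=O)[C@@H]1[C@@H](C)C(C)=C[C@@H](C)C1(C)C | intermediate
20 | [(1R,2R,5R)-2,3,5,6,6-pentamethylcyclohex-3-en-1-yl]methanol | OC[C@@H]1[C@@H](C)C(C)=C[C@@H](C)C1(C)C | intermediate
21 | (1R,2R,5R)-2,3,5,6,6-pentamethylcyclohex-3-ene-1-carbaldehyde | O=C[C@@H]1[C@@H](C)C(C)=C[C@@H](C)C1(C)C | intermediate
22 | (2R)-3-bromo-2-methylpropan-1-ol | BrC[C@H](C)CO | starting material
23 | [(2R)-3-bromo-2-methylpropoxy](tert-butyl)dimethylsilane | BrC[C@H](C)CO[Si](C)(C)C(C)(C)C | intermediate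
24 | {(2R)-3-[(tert-butyldimethylsilyl)oxy]-2-methylpropyl}triphenylphosphonium bromide | [Br-].CC(C)(C)[Si](C)(C)OC[C@@H](C)C[P+](c1ccccc1)(c1ccccc1)c1ccccc1 | intermediate
25 | {(2R)-3-[(tert-butyldimethylsilyl)oxy]-2-methylpropylidene}triphenyl-λ5-phosphane (not isolated) | CC(C)(C)[Si](C)(C)OC[C@@H](C)C=P(c1ccccc1)(c1ccccc1)c1ccccc1 | intermediate
26 | tert-butyldimethyl{[(2S,3Z)-2-methyl-4-[(1R,2R,5R)-2,3,5,6,6-pentamethylcyclohex-3-en-1-yl]but-3-en-1-yl]oxy}silane | CC(C)(C)[Si](C)(C)OC[C@@H](C)/C=C\[C@@H]1[C@@H](C)C(C)=C[C@@H](C)C1(C)C | intermediate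
27 | tert-butyldimethyl{[(2S)-2-methyl-4-[(1R,2R,5R)-2,3,5,6,6-pentamethylcyclohex-3-en-1-yl]butyl]oxy}silane | CC(C)(C)[Si](C)(C)OC[C@@H](C)CC[C@@H]1[C@@H](C)C(C)=C[C@@H](C)C1(C)C | intermediate
28 | (2S)-2-methyl-4-[(1R,2R,5R)-2,3,5,6,6-pentamethylcyclohex-3-en-1-yl]butan-1-ol | OC[C@@H](C)CC[C@@H]1[C@@H](C)C(C)=C[C@@H](C)C1(C)C | intermediate
29 | (2S)-2-methyl-4-[(1R,2R,5R)-2,3,5,6,6-pentamethylcyclohex-3-en-1-yl]butanal | O=C[C@@H](C)CC[C@@H]1[C@@H](C)C(C)=C[C@@H](C)C1(C)C | intermediate
30 | (3S)-3-methyl-5-[(1R,2R,5R)-2,3,5,6,6-pentamethylcyclohex-3-en-1-yl]pent-1-yne | C#C[C@@H](C)CC[C@@H]1[C@@H](C)C(C)=C[C@@H](C)C1(C)C | intermediate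
31 | 3-methylbut-2-enoyl chloride | CC(C)=CC(=O)Cl | starting material
32 | lithium (4S)-4-benzyl-2-oxo-1,3-oxazolidin-3-ide (not isolated) | [Li+].O=C1[N-][C@@H](Cc2ccccc2)CO1 | intermediate
33 | (4S)-4-benzyl-3-(3-methylbut-2-enoyl)-1,3-oxazolidin-2-one | CC(C)=CC(=O)N1[C@@H](Cc2ccccc2)COC1=O | intermediate
34 | sodium (1Z)-1-[(4S)-4-benzyl-2-oxo-1,3-oxazolidin-3-yl]-3-methylbuta-1,3-dien-1-olate (not isolated) | [Na+].C=C(C)/C=C(\[O-])N1[C@@H](Cc2ccccc2)COC1=O | intermediate
35 | (4S)-4-benzyl-3-[(2S)-2,3-dimethylbut-3-enoyl]-1,3-oxazolidin-2-one | C=C(C)[C@H](C)C(=O)N1[C@@H](Cc2ccccc2)COC1=O | intermediate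
36 | (2S)-2,3-dimethylbut-3-en-1-ol | OC[C@@H](C)C(C)=C | intermediate
37 | (3S)-4-bromo-2,3-dimethylbut-1-ene | BrC[C@@H](C)C(C)=C | intermediate
38 | (3S)-4-bromo-2-(chloromethyl)-3-methylbut-1-ene | BrC[C@@H](C)C(=C)CCl | intermediate
39 | [(2S)-2,3-dimethylbut-3-en-1-yl]magnesium bromide (not isolated) | Br[Mg]C[C@@H](C)C(C)=C | intermediate
40 | (3R,7S)-8-bromo-2,3,7-trimethyl-6-methylideneoct-1-ene | BrC[C@@H](C)C(=C)CC[C@@H](C)C(C)=C | intermediate
41 | 2-[(tert-butyldimethylsilyl)oxy]acetaldehyde | CC(C)(C)[Si](C)(C)OCC=O | starting material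
42 | ethyl 2-(triphenyl-λ5-phosphanylidene)propanoate | CCOC(=O)C(C)=P(c1ccccc1)(c1ccccc1)c1ccccc1 | starting material
43 | ethyl (2E)-4-[(tert-butyldimethylsilyl)oxy]-2-methylbut-2-enoate | CCOC(=O)/C(C)=C/CO[Si](C)(C)C(C)(C)C | intermediate
44 | (2E)-4-[(tert-butyldimethylsilyl)oxy]-2-methylbut-2-en-1-ol | OC/C(C)=C/CO[Si](C)(C)C(C)(C)C | intermediate
45 | (2E)-4-[(tert-butyldimethylsilyl)oxy]-2-methylbut-2-en-1-yl methanesulfonate (not isolated) | CS(=O)(=O)OC/C(C)=C/CO[Si](C)(C)C(C)(C)C | intermediate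
46 | tert-butyl{[(2E)-4-chloro-3-methylbut-2-en-1-yl]oxy}dimethylsilane | ClC/C(C)=C/CO[Si](C)(C)C(C)(C)C | intermediate
47 | [(2S,6R)-2,6,7-trimethyl-3-methylideneoct-7-en-1-yl]magnesium bromide (not isolated) | Br[Mg]C[C@@H](C)C(=C)CC[C@@H](C)C(C)=C | intermediate
48 | tert-butyldimethyl{[(2E,6R,10R)-3,6,10,11-tetramethyl-7-methylidenedodeca-2,11-dien-1-yl]oxy}silane | CC(C)(C)[Si](C)(C)OC/C=C(C)/CC[C@@H](C)C(=C)CC[C@@H](C)C(C)=C | intermediate
49 | (2E,6R,10R)-3,6,10,11-tetramethyl-7-methylidenedodeca-2,11-dien-1-ol | OC/C=C(C)/CC[C@@H](C)C(=C)CC[C@@H](C)C(C)=C | intermediate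
50 | diethyl (2E,6R,10R)-3,6,10,11-tetramethyl-7-methylidenedodeca-2,11-dien-1-yl phosphate | CCOP(=O)(OCC)OC/C=C(C)/CC[C@@H](C)C(=C)CC[C@@H](C)C(C)=C | intermediate
51 | bis(2-methylpropyl){(1E,3S)-3-methyl-5-[(1R,2R,5R)-2,3,5,6,6-pentamethylcyclohex-3-en-1-yl]pent-1-en-1-yl}alumane (not isolated) | CC(C)C[Al](CC(C)C)/C=C/[C@@H](C)CC[C@@H]1[C@@H](C)C(C)=C[C@@H](C)C1(C)C | intermediate
52 | (3R,5R,6R)-5-[(3S,4E,6S,9R,13R)-6-ethenyl-3,6,9,13,14-pentamethyl-10-methylidenepentadeca-4,14-dien-1-yl]-1,3,4,4,6-pentamethylcyclohex-1-ene (CNP0157304.1) | C=C[C@@](C)(/C=C/[C@@H](C)CC[C@@H]1[C@@H](C)C(C)=C[C@@H](C)C1(C)C)CC[C@@H](C)C(=C)CC[C@@H](C)C(=C)C | target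

**Totals**

Total step count: 30.
Longest linear sequence: 16 steps (steps 1–10, 13–17 and 30).

**Steps most likely to fail**

Step 8. In the enforced boat the Z-methyl on C10 is pressed against one methyl on C14, so the shift may become slow enough that silyl migration to carbon or loss of the ketene acetal overtakes it. The fallback rearranges the less crowded diastereomeric lactone and corrects C9 afterwards by equilibration; it sets out from aldehyde 8 and comes back at aldehyde 21. (E)-2-Bromobut-2-ene (C/C=C(C)/Br) and t-BuLi give (2Z)-but-2-en-2-yllithium F1, which adds to 8 to give (2E,4R,5S)-3,5,6,6-tetramethylocta-2,7-dien-4-ol F2. Dess–Martin oxidation gives (2E,5S)-3,5,6,6-tetramethylocta-2,7-dien-4-one F3, and Felkin–Anh-controlled Luche reduction (NaBH4, CeCl3·7H2O, MeOH, −78 °C) should give the anti alcohol (2E,4S,5S)-3,5,6,6-tetramethylocta-2,7-dien-4-ol F4. Hydroboration–oxidation as in step 6 gives (4S,5S,6E)-3,3,4,6-tetramethyloct-6-ene-1,5-diol F5, and oxidative lactonisation as in step 7 gives the trans lactone (5S,6S)-6-[(2E)-but-2-en-2-yl]-4,4,5-trimethyloxan-2-one F6. In its boat the C10 methyl and the C13 methyl both point away from the C14 methyls. Rearrangement under the conditions of step 8 should give the all-cis acid (1S,2R,5R)-2,3,5,6,6-pentamethylcyclohex-3-ene-1-carboxylic acid F7, which has C10 and C13 as in 19 and is epimeric only at C9. LiAlH4 gives [(1S,2R,5R)-2,3,5,6,6-pentamethylcyclohex-3-en-1-yl]methanol F8, Dess–Martin oxidation gives (1S,2R,5R)-2,3,5,6,6-pentamethylcyclohex-3-ene-1-carbaldehyde F9, and base equilibration of the α-centre (DBU, CH2Cl2) should move the formyl group trans to the C10 methyl and so give 21; the equilibrium position is an estimate and the epimers may need separation.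

Step 30. Facial control by the catalyst at C3 may be incomplete with two chiral, hindered partners (the alkenylalane is α-branched), and a C3 epimer of a hydrocarbon could not be separated; transfer of an isobutyl group is a second possible leak. The fallback sets C3 by reagent-controlled epoxidation and stereospecific epoxide opening; it sets out from alcohol 49 and alkyne 30 and comes back at target 52. Sharpless asymmetric epoxidation of 49 (Ti(Oi-Pr)4, D-(−)-diethyl tartrate, t-BuOOH, CH2Cl2, −20 °C) gives [(2R,3R)-3-methyl-3-[(3R,7R)-3,7,8-trimethyl-4-methylidenenon-8-en-1-yl]oxiran-2-yl]methanol F10. Alkyne 30 is converted (n-BuLi, then Et2AlCl, PhMe) into diethyl{(3S)-3-methyl-5-[(1R,2R,5R)-2,3,5,6,6-pentamethylcyclohex-3-en-1-yl]pent-1-yn-1-yl}alumane F11, which should open F10 at the tertiary carbon C3 with inversion. This gives the 1,2-diol (2S,3R,6R,10R)-3,6,10,11-tetramethyl-7-methylidene-3-{(3S)-3-methyl-5-[(1R,2R,5R)-2,3,5,6,6-pentamethylcyclohex-3-en-1-yl]pent-1-yn-1-yl}dodec-11-ene-1,2-diol F12, which already carries the quaternary centre. Corey–Winter olefination follows: thiocarbonyldiimidazole gives the cyclic thionocarbonate (1,3-dioxolane-2-thione) of F12 F13, and 1,3-dimethyl-2-phenyl-1,3,2-diazaphospholidine at 40 °C gives the enyne (3R,5R,6R)-5-[(3S,6S,9R,13R)-6-ethenyl-3,6,9,13,14-pentamethyl-10-methylidenepentadec-14-en-4-yn-1-yl]-1,3,4,4,6-pentamethylcyclohex-1-ene F14 with the C1=C2 vinyl group in place. Dissolving-metal reduction of the alkyne (Na, NH3, THF, −78 °C) should give the (E)-C4=C5 alkene, that is 52.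

Step 27. The organocopper intermediate may attack the distal allylic carbon (C2) or the Grignard reagent may homocouple, giving branched or dimeric hydrocarbons that are hard to remove. The fallback is sulfone alkylation followed by desulfonylation; it sets out from bromide 40 and comes back at silyl ether 48. PhSO2Na in DMF converts 40 into {[(2S,6R)-2,6,7-trimethyl-3-methylideneoct-7-en-1-yl]sulfonyl}benzene F15. Deprotonation (n-BuLi, THF, −78 °C) and alkylation with chloride 46, which sulfonyl carbanions attack directly at the primary allylic carbon, give tert-butyldimethyl{[(2E,6S,10R)-3,6,10,11-tetramethyl-7-methylidene-5-(phenylsulfonyl)dodeca-2,11-dien-1-yl]oxy}silane F16 as a mixture of epimers at the sulfonyl-bearing carbon. Reductive desulfonylation (Na/Hg, Na2HPO4, MeOH, −20 °C) removes that centre and should give 48.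

Further compounds
F1 | step 8 | (2Z)-but-2-en-2-yllithium | C/C=C(C)/[Li]
F2 | step 8 | (2E,4R,5S)-3,5,6,6-tetramethylocta-2,7-dien-4-ol | C/C=C(\C)[C@H](O)[C@@H](C)C(C)(C)C=C
F3 | step 8 | (2E,5S)-3,5,6,6-tetramethylocta-2,7-dien-4-one | C/C=C(\C)C(=O)[C@@H](C)C(C)(C)C=C
F4 | step 8 | (2E,4S,5S)-3,5,6,6-tetramethylocta-2,7-dien-4-ol | C/C=C(\C)[C@@H](O)[C@@H](C)C(C)(C)C=C
F5 | step 8 | (4S,5S,6E)-3,3,4,6-tetramethyloct-6-ene-1,5-diol | C/C=C(\C)[C@@H](O)[C@@H](C)C(C)(C)CCO
F6 | step 8 | (5S,6S)-6-[(2E)-but-2-en-2-yl]-4,4,5-trimethyloxan-2-one | C/C=C(\C)[C@H]1OC(=O)CC(C)(C)[C@@H]1C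
F7 | step 8 | (1S,2R,5R)-2,3,5,6,6-pentamethylcyclohex-3-ene-1-carboxylic acid | OC(=O)[C@H]1[C@@H](C)C(C)=C[C@@H](C)C1(C)C
F8 | step 8 | [(1S,2R,5R)-2,3,5,6,6-pentamethylcyclohex-3-en-1-yl]methanol | OC[C@H]1[C@@H](C)C(C)=C[C@@H](C)C1(C)C
F9 | step 8 | (1S,2R,5R)-2,3,5,6,6-pentamethylcyclohex-3-ene-1-carbaldehyde | O=C[C@H]1[C@@H](C)C(C)=C[C@@H](C)C1(C)C
F10 | step 30 | [(2R,3R)-3-methyl-3-[(3R,7R)-3,7,8-trimethyl-4-methylidenenon-8-en-1-yl]oxiran-2-yl]methanol | OC[C@H]1O[C@]1(C)CC[C@@H](C)C(=C)CC[C@@H](C)C(C)=C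
F11 | step 30 | diethyl{(3S)-3-methyl-5-[(1R,2R,5R)-2,3,5,6,6-pentamethylcyclohex-3-en-1-yl]pent-1-yn-1-yl}alumane | CC[Al](CC)C#C[C@@H](C)CC[C@@H]1[C@@H](C)C(C)=C[C@@H](C)C1(C)C
F12 | step 30 | (2S,3R,6R,10R)-3,6,10,11-tetramethyl-7-methylidene-3-{(3S)-3-methyl-5-[(1R,2R,5R)-2,3,5,6,6-pentamethylcyclohex-3-en-1-yl]pent-1-yn-1-yl}dodec-11-ene-1,2-diol | OC[C@@H](O)[C@@](C)(C#C[C@@H](C)CC[C@@H]1[C@@H](C)C(C)=C[C@@H](C)C1(C)C)CC[C@@H](C)C(=C)CC[C@@H](C)C(C)=C
F13 | step 30 | cyclic thionocarbonate of F12, (4S)-4-substituted 1,3-dioxolane-2-thione with the (R)-configured quaternary carbon | S=C1OC[C@@H](O1)[C@@](C)(C#C[C@@H](C)CC[C@@H]2[C@@H](C)C(C)=C[C@@H](C)C2(C)C)CC[C@@H](C)C(=C)CC[C@@H](C)C(C)=C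
F14 | step 30 | (3R,5R,6R)-5-[(3S,6S,9R,13R)-6-ethenyl-3,6,9,13,14-pentamethyl-10-methylidenepentadec-14-en-4-yn-1-yl]-1,3,4,4,6-pentamethylcyclohex-1-ene | C=C[C@@](C)(C#C[C@@H](C)CC[C@@H]1[C@@H](C)C(C)=C[C@@H](C)C1(C)C)CC[C@@H](C)C(=C)CC[C@@H](C)C(C)=C
F15 | step 27 | {[(2S,6R)-2,6,7-trimethyl-3-methylideneoct-7-en-1-yl]sulfonyl}benzene | O=S(=O)(C[C@@H](C)C(=C)CC[C@@H](C)C(C)=C)c1ccccc1
F16 | step 27 | tert-butyldimethyl{[(2E,6S,10R)-3,6,10,11-tetramethyl-7-methylidene-5-(phenylsulfonyl)dodeca-2,11-dien-1-yl]oxy}silane (both C5 epimers) | CC(C)(C)[Si](C)(C)OC/C=C(C)/CC([C@@H](C)C(=C)CC[C@@H](C)C(C)=C)S(=O)(=O)c1ccccc1
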